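**Strategy.** Everything rests on making the cyclohexenone ring (C1, C7, C8, C9(=O), C10, C11 of the tricyclo[5.4.0.0^{2,8}]undecane) last, from a cyclopentanone: C10 is inserted between C9 and C11 by FeCl3 opening of a siloxycyclopropane, and loss of HCl gives the C9(=O)–C10H=C11(CH3) enone that the step exploits. The precursor is a bicyclo[2.1.1]hexan-2-one spanned by the oxygenated four-carbon bridge; it arises from a transannular crossed [2+2] photocycloaddition of an (E,E)-cyclodeca-2,8-dienone whose Roche-ester stereocentre steers both alkene faces. The carbinol centres come from an Ipc2B aldol and an Evans–Tishchenko reduction.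

Key step: step 16

Remark: centres that the route removes later (the carbinol carbon made in step 11, the C–Cl carbon of 23) are carried as epimer mixtures and left undefined in the SMILES; compound 6 is sold as its dimer and reacts as the monomer.

Step 1
Reactants: 1 methyl (R)-3-hydroxy-2-methylpropanoate
Product: 2 methyl (R)-3-(tert-butyldimethylsilyloxy)-2-methylpropanoate
Conditions: TBSCl, imidazole, CH2Cl2, 0 °C → rt
Reagents that add atoms: tert-butyldimethylsilyl chloride, CC(C)(C)[Si](C)(C)Cl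
Why: Silyl ether protection of the primary alcohol should be clean and does not touch the α-stereocentre.

Step 2
Reactants: 2 methyl (R)-3-(tert-butyldimethylsilyloxy)-2-methylpropanoate
Product: 3 (R)-3-(tert-butyldimethylsilyloxy)-2-methylpropanal
Conditions: DIBAL-H, CH2Cl2, −78 °C; Rochelle salt
Reagents that add atoms: none
Why: Partial ester reduction with DIBAL-H stops at the aluminium hemiacetal at −78 °C and should give the aldehyde without epimerisation if it is used at once.

Step 3
Reactants: 3 (R)-3-(tert-butyldimethylsilyloxy)-2-methylpropanal; 4 diethyl (3-oxobutan-2-yl)phosphonate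
Product: 5 (S,E)-6-(tert-butyldimethylsilyloxy)-3,5-dimethylhex-3-en-2-one
Conditions: Ba(OH)2·8H2O, THF/H2O (40:1), rt
Reagents that add atoms: none
Why: Horner–Wadsworth–Emmons olefination with the α-methyl β-ketophosphonate under mild Ba(OH)2 activation should give the E-trisubstituted enone without epimerising the aldehyde.

Step 4
Reactants: 6 3-hydroxy-2,2-dimethylpropanal
Product: 7 (E)-4-iodo-2,2-dimethylbut-3-en-1-ol
Conditions: CrCl2, CHI3, THF, 0 °C
Reagents that add atoms: iodoform, IC(I)I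
Why: Takai olefination converts the aldehyde into the E-vinyl iodide through a gem-dichromium species and tolerates the free hydroxyl.

Step 5
Reactants: 7 (E)-4-iodo-2,2-dimethylbut-3-en-1-ol
Product: 8 (E)-4-iodo-2,2-dimethylbut-3-enal
Conditions: Dess–Martin periodinane, NaHCO3, CH2Cl2, 0 °C → rt
Reagents that add atoms: none
Why: Dess–Martin oxidation of the neopentyl alcohol should give the non-enolisable aldehyde.

Step 6
Reactants: 5 (S,E)-6-(tert-butyldimethylsilyloxy)-3,5-dimethylhex-3-en-2-one; 8 (E)-4-iodo-2,2-dimethylbut-3-enal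
Product: 11 (1E,4R,7E,9S)-10-(tert-butyldimethylsilyloxy)-4-hydroxy-1-iodo-3,3,7,9-tetramethyldeca-1,7-dien-6-one, via boron enolate 9 (not isolated), via boron aldolate 10 (not isolated)
Conditions: (−)-Ipc2BCl, Et3N, Et2O, −78 → 0 °C; 8, −78 → −20 °C; H2O2, pH 7 buffer, MeOH
Reagents that add atoms: none
Why: Boron-mediated aldol reaction in which Ipc2BCl/Et3N enolises the methyl group and the (−)-Ipc ligands should direct the dienolate to the Re face of the aldehyde, which sets the (4R)-carbinol under reagent control.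

Step 7
Reactants: 11 (1E,4R,7E,9S)-10-(tert-butyldimethylsilyloxy)-4-hydroxy-1-iodo-3,3,7,9-tetramethyldeca-1,7-dien-6-one; 12 3-methylbutanal
Product: 13 (1E,4R,6R,7E,9S)-10-(tert-butyldimethylsilyloxy)-6-hydroxy-1-iodo-3,3,7,9-tetramethyldeca-1,7-dien-4-yl 3-methylbutanoate
Conditions: SmI2 (20 mol %), THF, −10 °C
Reagents that add atoms: none
Why: Evans–Tishchenko reduction in which the samarium-bound hemiacetal of 12 delivers hydride intramolecularly through a chair-like chelate, which should set C6 anti to C4 and leave the 3-methylbutanoyl group on the C4 oxygen.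

Step 8
Reactants: 13 (1E,4R,6R,7E,9S)-10-(tert-butyldimethylsilyloxy)-6-hydroxy-1-iodo-3,3,7,9-tetramethyldeca-1,7-dien-4-yl 3-methylbutanoate; 14 3-methylbut-2-enoic acid
Product: 15 (1E,4R,6R,7E,9S)-10-(tert-butyldimethylsilyloxy)-1-iodo-3,3,7,9-tetramethyl-4-(3-methylbutanoyloxy)deca-1,7-dien-6-yl 3-methylbut-2-enoate
Conditions: DCC, DMAP (cat.), CH2Cl2, 0 °C → rt
Reagents that add atoms: none
Why: Steglich esterification of the free allylic alcohol should install the 3-methylbut-2-enoate without the deconjugation that the acid chloride and amine bases cause.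

Step 9
Reactants: 15 (1E,4R,6R,7E,9S)-10-(tert-butyldimethylsilyloxy)-1-iodo-3,3,7,9-tetramethyl-4-(3-methylbutanoyloxy)deca-1,7-dien-6-yl 3-methylbut-2-enoate
Product: 16 (1E,4R,6R,7E,9S)-10-hydroxy-1-iodo-3,3,7,9-tetramethyl-4-(3-methylbutanoyloxy)deca-1,7-dien-6-yl 3-methylbut-2-enoate
Conditions: HF·pyridine, pyridine, THF, 0 °C → rt
Reagents that add atoms: none
Why: Buffered fluoride cleavage of the primary silyl ether should leave both esters and the vinyl iodide intact.

Step 10
Reactants: 16 (1E,4R,6R,7E,9S)-10-hydroxy-1-iodo-3,3,7,9-tetramethyl-4-(3-methylbutanoyloxy)deca-1,7-dien-6-yl 3-methylbut-2-enoate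
Product: 17 (1E,4R,6R,7E,9S)-1-iodo-3,3,7,9-tetramethyl-4-(3-methylbutanoyloxy)-10-oxodeca-1,7-dien-6-yl 3-methylbut-2-enoate
Conditions: Dess–Martin periodinane, NaHCO3, CH2Cl2, 0 °C; used crude
Reagents that add atoms: none
Why: Dess–Martin oxidation under buffered neutral conditions should give the β,γ-unsaturated aldehyde without epimerising C9 or moving the alkene.

Step 11
Reactants: 17 (1E,4R,6R,7E,9S)-1-iodo-3,3,7,9-tetramethyl-4-(3-methylbutanoyloxy)-10-oxodeca-1,7-dien-6-yl 3-methylbut-2-enoate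
Product: 18 (1R,3R,5E,8S,9E)-7-hydroxy-4,4,8,10-tetramethyl-3-(3-methylbutanoyloxy)cyclodeca-5,9-dien-1-yl 3-methylbut-2-enoate (C7 epimers)
Conditions: CrCl2 (10 equiv), NiCl2 (2 mol %), DMSO/THF (3:1), 2 mM, rt
Reagents that add atoms: none
Why: Nozaki–Hiyama–Kishi reaction in which the alkenylchromium(III) species from the E-vinyl iodide adds to the aldehyde under neutral high-dilution conditions with retention of alkene geometry, closing the ten-membered ring and creating a carbinol centre that the next step removes.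

Step 12
Reactants: 18 (1R,3R,5E,8S,9E)-7-hydroxy-4,4,8,10-tetramethyl-3-(3-methylbutanoyloxy)cyclodeca-5,9-dien-1-yl 3-methylbut-2-enoate
Product: 19 (1R,3R,5E,8S,9E)-4,4,8,10-tetramethyl-3-(3-methylbutanoyloxy)-7-oxocyclodeca-5,9-dien-1-yl 3-methylbut-2-enoate
Conditions: Dess–Martin periodinane, NaHCO3, CH2Cl2, 0 °C; used crude
Reagents that add atoms: none
Why: Dess–Martin oxidation of the allylic alcohol should give the enone under neutral conditions that leave the doubly activated C8 centre intact.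

Step 13
Reactants: 19 (1R,3R,5E,8S,9E)-4,4,8,10-tetramethyl-3-(3-methylbutanoyloxy)-7-oxocyclodeca-5,9-dien-1-yl 3-methylbut-2-enoate
Product: 20 2,6,6,10-tetramethyl-5-(3-methylbutanoyloxy)-9-oxotricyclo[5.3.0.0^{2,8}]decan-3-yl 3-methylbut-2-enoate (cyclobutane centres as in 24, C10 methyl on the side of C7–H)
Conditions: hν (350 nm, Pyrex), degassed MeCN, 2 mM, rt
Reagents that add atoms: none
Why: Transannular enone–alkene [2+2] photocycloaddition in which the hexa-1,5-dien-3-one unit should close in the crossed sense (rule of five) to the bicyclo[2.1.1]hexan-2-one, the enone (C5=C6–C7=O, locants of 19) reaching C9=C10 on the face anti to the C8 methyl because A(1,3) strain with the C10 methyl holds C8–H in the alkene plane, while the ten-membered ring forces both bridge carbons onto the inner positions of the cyclobutane, so that all four new stereocentres follow from C8.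

Step 14
Reactants: 20 2,6,6,10-tetramethyl-5-(3-methylbutanoyloxy)-9-oxotricyclo[5.3.0.0^{2,8}]decan-3-yl 3-methylbut-2-enoate
Product: 21 2,6,6,10-tetramethyl-5-(3-methylbutanoyloxy)-9-(trimethylsilyloxy)tricyclo[5.3.0.0^{2,8}]dec-9-en-3-yl 3-methylbut-2-enoate
Conditions: TMSOTf, Et3N, CH2Cl2, 0 °C → rt
Reagents that add atoms: trimethylsilyl trifluoromethanesulfonate, C[Si](C)(C)OS(=O)(=O)C(F)(F)F
Why: Soft enolisation with TMSOTf/Et3N should silylate the ketone on its only enolisable side (the other α-carbon is a cyclobutane bridgehead) and leave the esters untouched.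

Step 15
Reactants: 21 2,6,6,10-tetramethyl-5-(3-methylbutanoyloxy)-9-(trimethylsilyloxy)tricyclo[5.3.0.0^{2,8}]dec-9-en-3-yl 3-methylbut-2-enoate
Product: 22 siloxycyclopropane of 21 (CH2 added across the enol ether C=C, on the side of the cyclobutane C–H)
Conditions: Et2Zn, CH2I2, CH2Cl2, 0 °C → rt
Reagents that add atoms: diiodomethane, ICI
Why: Simmons–Smith cyclopropanation (Furukawa reagent) of the electron-rich strained silyl enol ether should occur from the face next to the cyclobutane C–H, away from the cyclobutane methyl, and spare the electron-poor enoate.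

Step 16
Reactants: 22 siloxycyclopropane of 21
Product: 24 2,6,6,11-tetramethyl-5-(3-methylbutanoyloxy)-9-oxotricyclo[5.4.0.0^{2,8}]undec-10-en-3-yl 3-methylbut-2-enoate (CNP0335239.1), via β-chloro ketone 23 (not isolated)
Conditions: FeCl3 (2.5 equiv), DMF, 0 °C → rt; then NaOAc, MeOH, 40 °C
Reagents that add atoms: none
Why: FeCl3 oxidises the siloxycyclopropane by one electron, Me3SiCl is lost and the internal bond between the siloxy carbon (C9, locants of 24) and the methyl-bearing carbon (C11) breaks, so that the cyclopentanone ring (C1, C7, C8, C9, C11) becomes six-membered with the former cyclopropane CH2 as C10 and a tertiary radical at C11; a second FeCl3 transfers chlorine to give 23, and NaOAc removes HCl by E1cB through the C10 enolate. The closest known reaction is the Saegusa ring expansion of 1-siloxybicyclo[n.1.0]alkanes to cycloalk-2-enones (2-methylcycloalkanone to 3-methylcycloalk-2-enone). No ring is closed: the step is a one-carbon ring expansion in which the cyclopropane and the five-membered ring merge into the cyclohexenone. No stereocentre is created; the temporary centres at C9 and C11 disappear and the four cyclobutane centres and the two carbinol centres are not touched. The step needs internal rather than external cyclopropane cleavage, which the tertiary radical at C11 secures, and chlorine transfer faster than opening of the adjacent cyclobutane, which excess FeCl3 in DMF at 0 °C should favour. The elimination can only give the conjugated C10=C11 alkene because C8 is a bridgehead and cannot enolise.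

**Compound list**

1 | methyl (R)-3-hydroxy-2-methylpropanoate | COC(=O)[C@H](C)CO | starting material
2 | methyl (R)-3-(tert-butyldimethylsilyloxy)-2-methylpropanoate | COC(=O)[C@H](C)CO[Si](C)(C)C(C)(C)C | intermediate
3 | (R)-3-(tert-butyldimethylsilyloxy)-2-methylpropanal | O=C[C@H](C)CO[Si](C)(C)C(C)(C)C | intermediate
4 | diethyl (3-oxobutan-2-yl)phosphonate | CCOP(=O)(OCC)C(C)C(C)=O | starting material
5 | (S,E)-6-(tert-butyldimethylsilyloxy)-3,5-dimethylhex-3-en-2-one | CC(=O)/C(C)=C/[C@H](C)CO[Si](C)(C)C(C)(C)C | intermediate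
6 | 3-hydroxy-2,2-dimethylpropanal | OCC(C)(C)C=O | starting material
7 | (E)-4-iodo-2,2-dimethylbut-3-en-1-ol | OCC(C)(C)/C=C/I | intermediate
8 | (E)-4-iodo-2,2-dimethylbut-3-enal | O=CC(C)(C)/C=C/I | intermediate
9 | diisopinocampheylboron dienolate of 5 | C[C@H]1[C@@H](C[C@@H]2C[C@H]1C2(C)C)B(OC(=C)/C(C)=C/[C@H](C)CO[Si](C)(C)C(C)(C)C)[C@@H]3C[C@@H]4C[C@H]([C@H]3C)C4(C)C | intermediate
10 | diisopinocampheylboron aldolate of 11 | C[C@H]1[C@@H](C[C@@H]2C[C@H]1C2(C)C)B(O[C@H](CC(=O)/C(C)=C/[C@H](C)CO[Si](C)(C)C(C)(C)C)C(C)(C)/C=C/I)[C@@H]3C[C@@H]4C[C@H]([C@H]3C)C4(C)C | intermediate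
11 | (1E,4R,7E,9S)-10-(tert-butyldimethylsilyloxy)-4-hydroxy-1-iodo-3,3,7,9-tetramethyldeca-1,7-dien-6-one | I/C=C/C(C)(C)[C@H](O)CC(=O)/C(C)=C/[C@H](C)CO[Si](C)(C)C(C)(C)C | intermediate
12 | 3-methylbutanal | CC(C)CC=O | starting material
13 | (1E,4R,6R,7E,9S)-10-(tert-butyldimethylsilyloxy)-6-hydroxy-1-iodo-3,3,7,9-tetramethyldeca-1,7-dien-4-yl 3-methylbutanoate | I/C=C/C(C)(C)[C@H](OC(=O)CC(C)C)C[C@@H](O)/C(C)=C/[C@H](C)CO[Si](C)(C)C(C)(C)C | intermediate
14 | 3-methylbut-2-enoic acid | CC(C)=CC(=O)O | starting material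
15 | (1E,4R,6R,7E,9S)-10-(tert-butyldimethylsilyloxy)-1-iodo-3,3,7,9-tetramethyl-4-(3-methylbutanoyloxy)deca-1,7-dien-6-yl 3-methylbut-2-enoate | I/C=C/C(C)(C)[C@H](OC(=O)CC(C)C)C[C@@H](OC(=O)C=C(C)C)/C(C)=C/[C@H](C)CO[Si](C)(C)C(C)(C)C | intermediate
16 | (1E,4R,6R,7E,9S)-10-hydroxy-1-iodo-3,3,7,9-tetramethyl-4-(3-methylbutanoyloxy)deca-1,7-dien-6-yl 3-methylbut-2-enoate | I/C=C/C(C)(C)[C@H](OC(=O)CC(C)C)C[C@@H](OC(=O)C=C(C)C)/C(C)=C/[C@H](C)CO | intermediate
17 | (1E,4R,6R,7E,9S)-1-iodo-3,3,7,9-tetramethyl-4-(3-methylbutanoyloxy)-10-oxodeca-1,7-dien-6-yl 3-methylbut-2-enoate | I/C=C/C(C)(C)[C@H](OC(=O)CC(C)C)C[C@@H](OC(=O)C=C(C)C)/C(C)=C/[C@H](C)C=O | intermediate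
18 | (1R,3R,5E,8S,9E)-7-hydroxy-4,4,8,10-tetramethyl-3-(3-methylbutanoyloxy)cyclodeca-5,9-dien-1-yl 3-methylbut-2-enoate (C7 epimers) | CC(C)=CC(=O)O[C@@H]1C[C@@H](OC(=O)CC(C)C)C(C)(C)/C=C/C(O)[C@@H](C)/C=C1\C | intermediate
19 | (1R,3R,5E,8S,9E)-4,4,8,10-tetramethyl-3-(3-methylbutanoyloxy)-7-oxocyclodeca-5,9-dien-1-yl 3-methylbut-2-enoate | CC(C)=CC(=O)O[C@@H]1C[C@@H](OC(=O)CC(C)C)C(C)(C)/C=C/C(=O)[C@@H](C)/C=C1\C | intermediate
20 | 2,6,6,10-tetramethyl-5-(3-methylbutanoyloxy)-9-oxotricyclo[5.3.0.0^{2,8}]decan-3-yl 3-methylbut-2-enoate (C10 methyl on the side of C7–H) | CC(C)=CC(=O)O[C@@H]1C[C@@H](OC(=O)CC(C)C)C(C)(C)[C@@H]2[C@H]3C(=O)[C@@H](C)[C@@H]2[C@]31C | intermediate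
21 | 2,6,6,10-tetramethyl-5-(3-methylbutanoyloxy)-9-(trimethylsilyloxy)tricyclo[5.3.0.0^{2,8}]dec-9-en-3-yl 3-methylbut-2-enoate | CC(C)=CC(=O)O[C@@H]1C[C@@H](OC(=O)CC(C)C)C(C)(C)[C@@H]2[C@H]3C(O[Si](C)(C)C)=C(C)[C@@H]2[C@]31C | intermediate
22 | siloxycyclopropane of 21 (CH2 bridging C9 and C10 on the side of C7–H) | CC(C)=CC(=O)O[C@@H]1C[C@@H](OC(=O)CC(C)C)C(C)(C)[C@@H]2[C@H]3[C@@]4(O[Si](C)(C)C)C[C@@]4(C)[C@@H]2[C@]31C | intermediate
23 | 11-chloro-2,6,6,11-tetramethyl-5-(3-methylbutanoyloxy)-9-oxotricyclo[5.4.0.0^{2,8}]undecan-3-yl 3-methylbut-2-enoate (C11 epimers) | CC(C)=CC(=O)O[C@@H]1C[C@@H](OC(=O)CC(C)C)C(C)(C)[C@@H]2[C@H]3C(=O)CC(C)(Cl)[C@@H]2[C@]31C | intermediate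
24 | 2,6,6,11-tetramethyl-5-(3-methylbutanoyloxy)-9-oxotricyclo[5.4.0.0^{2,8}]undec-10-en-3-yl 3-methylbut-2-enoate (CNP0335239.1) | CC(C)=CC(=O)O[C@@H]1C[C@@H](OC(=O)CC(C)C)C(C)(C)[C@@H]2[C@H]3C(=O)C=C(C)[C@@H]2[C@]31C | target

**Count.** Total: 16 steps. Longest linear sequence: 14 steps (steps 1–3 and 6–16, from 1 to 24).

**Steps most likely to fail**

Step 13. E/Z isomerisation of the strained enone and α-cleavage of the β,γ-unsaturated ketone may outrun transannular bonding, and facial control by C8 may be incomplete in the flexible ring. The fallback sets out from 18 and replaces the enone triplet by a ground-state copper template: copper(I)-catalysed crossed [2+2] photocycloaddition of the 1,5-diene (CuOTf, hν 254 nm, Et2O), in which the free hydroxyl helps binding, should give tricyclic alcohol F1. Dess–Martin oxidation of F1 comes back to the route at 20.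

Step 16. The tertiary radical at C11 sits next to the cyclobutane and may fragment it (cyclobutylcarbinyl opening) before chlorine transfer. The fallback sets out from 21 and avoids a free radical or cation at C11. Dibromocarbene addition (CHBr3, KOtBu, pentane, −30 °C) should give dibromocyclopropane F2. Warming F2 in toluene (80 °C) opens it in a concerted disrotatory way with loss of bromide and then Me3SiBr, which expands the same ring to 2-bromo enone F3. Radical debromination of F3 (Bu3SnH, AIBN, benzene, 80 °C) comes back at 24.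

Step 11. Oligomerisation and drift of the β,γ-unsaturated aldehyde into conjugation may compete with the slow closure of the strained ten-membered ring. The fallback sets out from 16 and closes the ring by metathesis. Palladium-catalysed hydrodeiodination (Pd(PPh3)4, Bu3SnH, THF) should give terminal alkene F4. Dess–Martin oxidation gives aldehyde F5, and vinylmagnesium bromide (THF, −78 °C) gives divinyl carbinol F6. Ring-closing metathesis of F6 (Grubbs second-generation catalyst, 1 mM, CH2Cl2, 40 °C) comes back at 18.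

**Further compounds**

F1 | step 13 | 9-hydroxy-2,6,6,10-tetramethyl-5-(3-methylbutanoyloxy)tricyclo[5.3.0.0^{2,8}]decan-3-yl 3-methylbut-2-enoate (C9 epimers) | CC(C)=CC(=O)O[C@@H]1C[C@@H](OC(=O)CC(C)C)C(C)(C)[C@@H]2[C@H]3C(O)[C@@H](C)[C@@H]2[C@]31C
F2 | step 16 | dibromocyclopropane of 21 (CBr2 bridging C9 and C10 on the side of C7–H) | CC(C)=CC(=O)O[C@@H]1C[C@@H](OC(=O)CC(C)C)C(C)(C)[C@@H]2[C@H]3[C@@]4(O[Si](C)(C)C)C(Br)(Br)[C@@]4(C)[C@@H]2[C@]31C
F3 | step 16 | 10-bromo-2,6,6,11-tetramethyl-5-(3-methylbutanoyloxy)-9-oxotricyclo[5.4.0.0^{2,8}]undec-10-en-3-yl 3-methylbut-2-enoate | CC(C)=CC(=O)O[C@@H]1C[C@@H](OC(=O)CC(C)C)C(C)(C)[C@@H]2[C@H]3C(=O)C(Br)=C(C)[C@@H]2[C@]31C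
F4 | step 11 | (4R,6R,7E,9S)-10-hydroxy-3,3,7,9-tetramethyl-4-(3-methylbutanoyloxy)deca-1,7-dien-6-yl 3-methylbut-2-enoate | C=CC(C)(C)[C@H](OC(=O)CC(C)C)C[C@@H](OC(=O)C=C(C)C)/C(C)=C/[C@H](C)CO
F5 | step 11 | (4R,6R,7E,9S)-3,3,7,9-tetramethyl-4-(3-methylbutanoyloxy)-10-oxodeca-1,7-dien-6-yl 3-methylbut-2-enoate | C=CC(C)(C)[C@H](OC(=O)CC(C)C)C[C@@H](OC(=O)C=C(C)C)/C(C)=C/[C@H](C)C=O
F6 | step 11 | (4R,6R,7E,9S)-10-hydroxy-3,3,7,9-tetramethyl-4-(3-methylbutanoyloxy)dodeca-1,7,11-trien-6-yl 3-methylbut-2-enoate (C10 epimers) | C=CC(C)(C)[C@H](OC(=O)CC(C)C)C[C@@H](OC(=O)C=C(C)C)/C(C)=C/[C@H](C)C(O)C=C
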